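Ring atoms are numbered C1–C6 and the exocyclic methylene C7, as in the target's name. The β face is the face of the hydroxyls on C1, C2 and C4; the α face carries C7 and the C3 benzoate.

## Analysis of the target

Target 15 is a cyclohexene (alkene C5=C6) in which every sp3 ring carbon bears oxygen. C1 is a quaternary carbinol that also carries C7, C2 and C4 are secondary carbinols, and of the five oxygens only O3 and O7 are benzoylated. The four stereocentres C1–C4 are contiguous: C1/C2 are cis, C2/C3 and C3/C4 are trans, and the absolute configuration is 1S,2S,3R,4S. The sensitive points are the two esters, each flanked by free hydroxyls to which it can migrate under base, and the two allylic carbinols C1 (tertiary) and C4 (secondary), which can ionize under strong acid. The carbon skeleton is trivial, a six-membered ring with one carbon (C7) para to the C4 oxygen. The hard parts are the absolute configuration of the fully substituted C1, the facial placement of three more oxygens, and telling O3 and O7 apart from O1, O2 and O4. The plan rests on one feature: with C2–C3 returned to an alkene and C4 to a carbonyl, C1 and C7 lie on the mirror plane of an achiral 4-hydroxycyclohexa-2,5-dienone whose enone arms are C2=C3 and C6=C5. Since O1 and O2 are cis, a two-atom tether hung on O1 can put an oxygen on C2 and nowhere else, and a chiral catalyst that chooses C2 over C6 fixes C1 and C2 together. The unused arm, C5=C6–C4=O, is then the enone through which O3 (via the C3 enol) and the C4 carbinol are introduced.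

## Retrosynthetic reasoning

**15 ⇒ 14.** The two O–C(acetal) bonds of a cyclic acetal across O1 and O2 are cut last. Keeping O1 and O2 tied together until the end means that only O3 and O4 are ever free, so neither ester has a neighbouring hydroxyl to migrate to during the route. The forward step has to hydrolyse an aldehyde-derived dioxolane without ionizing the allylic C–O bonds at C1 and C4.

**14 ⇒ 13.** The C4–H bond is cut, taking the allylic alcohol back to the enone. The carbonyl is needed earlier to activate C3, and its 1,2-reduction is the natural way to set C4. The forward reduction must avoid the conjugate position and deliver hydride on the α face, so that O4 ends up trans to the C3 benzoate.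

**13 ⇒ 11 + 12 ⇒ 8 ⇒ 7.** The ester bond at O3 is cut to hydroxy ketone 11 and benzoyl chloride 12, and the C3–O bond is then cut back to the C3 methylene of enone 7 via silyl dienol ether 8. C3 is the only enolizable position of 7 because C1 is quaternary, so no regiochemical question arises. The forward oxidation of the enol ether must occur on the α face, anti to the C2–O bond, and the enolization must not expel O2, which sits β to the carbonyl.

**7 ⇒ 4 + 5 (key disconnection).** The O2–C2 bond and the O1–C(acetal) bond are cut, which removes the dioxolane ring and all three stereocentres of 7 at once. What remains is the achiral para-quinol 4 and 2-methylpropanal 5. No other cut simplifies as much, because it is the only one that leads to a precursor with a mirror plane. The forward reaction must form the hemiacetal on the tertiary hydroxyl and then add its oxygen to one of two enantiotopic enone arms under the control of a chiral phosphoric acid.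

**4 ⇒ 3.** The C1–O bond is cut, returning the dienone to phenol 3. The forward reaction is an oxidative dearomatization in aqueous medium by a trivalent iodine oxidant, with the C1 oxygen entering para to the phenol oxygen.

**3 ⇒ 1 + 2.** The ester bond at O7 is cut to 4-(hydroxymethyl)phenol 1 and benzoic acid 2. Acylating 1 with 12 under base would go to the phenol oxygen first, and a phenoxide of 3 would expel its benzylic ester by 1,6-elimination. The ester is therefore made under neutral redox-condensation conditions, which act only on the aliphatic hydroxyl.

## Alternatives that were turned down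

**Alternative 1: ring closure between C6 and C1 by a chromium-mediated addition.** The ring would be opened at C1–C6 to the open-chain ketone (Z)-1,4-bis[(tert-butyldimethylsilyl)oxy]-7-iodo-3,5-bis[(4-methoxybenzyl)oxy]hept-6-en-2-one A2. In the forward step, CrCl2 (divalent chromium) with catalytic NiCl2 (divalent nickel) would metalate the carbon–iodine bond of A2, and the resulting C6 nucleophile would add to the C1 carbonyl to give cyclohexenol A1.
- For it: C2, C3 and C4 arrive with fixed configuration, and the protecting groups of A1 (silyl on O3 and O7, 4-methoxybenzyl on O2 and O4) map exactly onto the ester pattern of 15. Desilylation, double benzoylation with 12 and oxidative ether removal would finish the synthesis without any facial-selectivity question at C3 or C4. On oxygen differentiation this plan is stronger than the chosen one.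
- Against it: A2 is a seven-carbon chain with three stereocentres and four protecting groups that must be built over many steps. Alkenyl–chromium additions are far slower to ketones than to aldehydes and need a large excess of a toxic metal salt. The one new stereocentre, C1, depends on how the α-alkoxy ketone folds, which is hard to predict, and that ketone can epimerize at C2.
- Comparison: the chosen route makes C1 and C2 from an achiral, two-step precursor with a catalyst and needs eight steps in all, at the price of setting C3 and C4 by substrate control.

**Alternative 2: hydroxyl-directed epoxidation of an exocyclic alkene, then opening by benzoate.** The C1–O and C7–O bonds would be traced to the spiro-oxirane A3, made from the dienol 6-[(tert-butyldimethylsilyl)oxy]-2-hydroxy-3-methylidenecyclohex-4-en-1-yl benzoate A4. VO(acac)2 with tert-butyl hydroperoxide would epoxidize the C1=C7 alkene on the face of the C2 hydroxyl. Opening of A3 at C7 by a benzoate salt and desilylation would give 15.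
- For it: the directing effect of an allylic hydroxyl in vanadium-catalysed epoxidation is among the most dependable ways to set a cis relationship. On that point it is more predictable than enantiotopic-arm selection by an organocatalyst. The opening also installs the O7 ester and frees O1 in one operation.
- Against it: A3 is a vinyl oxirane with a tertiary allylic C1, so SN2′ attack and ionization at C1 compete with attack at C7. The opening needs a basic carboxylate next to a free C2 hydroxyl and a C3 benzoate, which invites acyl migration. A4, a cross-conjugated diene with three differentiated oxygens on three stereocentres, is itself a demanding, aromatization-prone intermediate, so the stereochemical problem is only moved, not solved.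
- Comparison: the chosen strategy has O7 benzoylated from the first step and needs no chiral, non-racemic diene. It is weaker only in that C1/C2 rest on a catalyst rather than on a directing group.

**Alternative 3: singlet-oxygen cycloaddition to a trans-dihydrodiol diene.** Both the C1–O and C4–O bonds would be cut through the endoperoxide A5. Sensitized singlet oxygen would add across C1 and C4 of trans-[5-(benzoyloxy)-6-hydroxycyclohexa-1,3-dien-1-yl]methyl benzoate A6 on the face of the C2 hydroxyl. Reduction of the O–O bond of A5 would give 15 directly.
- For it: C1 and C4 are created together with exactly the required cis-1,4 relationship, both esters are already in place, no protecting group is used, and only one step follows the key step. The hydroxyl steering and the steric shielding by the C3 benzoate point the same way. On step economy after the key step and on atom economy it beats the chosen route.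
- Against it: A6 is a monoester of an arene trans-dihydrodiol, which aromatizes readily by loss of water or benzoic acid. Its enantioselective preparation, and the selective benzoylation of O3 over O2, are not short. A5 is base-sensitive at C4–H.
- Comparison: the chosen route trades this brevity for a stable, achiral, crystalline-type precursor and a catalytic enantio-determining step, and spends five steps after the key step.

Key step: step 3

## Route

Remark on the chemistry: TRIP is 3,3′-bis(2,4,6-triisopropylphenyl)-1,1′-binaphthyl-2,2′-diyl hydrogen phosphate. Which enantiomer leads to 7 rather than its mirror image is not predicted here, so a pilot run settles the choice.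

Step 1
Reactants: 1 4-(hydroxymethyl)phenol; 2 benzoic acid
Product: 3 (4-hydroxyphenyl)methyl benzoate
Conditions: PPh3, DIAD, THF, 0 °C → rt
Reagents that add atoms: benzoic acid (2), O=C(O)c1ccccc1
Why: Mitsunobu esterification: only the aliphatic hydroxyl forms an alkoxyphosphonium ion that can be displaced at carbon, and the carboxylic acid, far more acidic than the phenol, supplies the nucleophile, so the phenol stays free. No base is present, which avoids the phenoxide that would eject the benzylic ester.

Step 2
Reactants: 3 (4-hydroxyphenyl)methyl benzoate
Product: 4 (1-hydroxy-4-oxocyclohexa-2,5-dien-1-yl)methyl benzoate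
Conditions: PhI(OAc)2, MeCN/H2O (3:1), 0 °C
Reagents that add atoms: water, O
Why: Oxidative dearomatization of a para-substituted phenol by a trivalent iodine reagent: the phenol oxygen binds to iodine, water attacks the para carbon and iodobenzene leaves, giving the 4-hydroxycyclohexa-2,5-dienone. The product is achiral, with a mirror plane through C1, C7 and C4.

Step 3
Reactants: 4 (1-hydroxy-4-oxocyclohexa-2,5-dien-1-yl)methyl benzoate; 5 2-methylpropanal
Product: 7 [(2R,3aS,7aS)-5-oxo-2-(propan-2-yl)-3a,4,5,7a-tetrahydro-2H-1,3-benzodioxol-7a-yl]methyl benzoate, via hemiacetal 6 (not isolated)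
Conditions: TRIP (10 mol %, the enantiomer that furnishes 7), 5 (3 equiv, freshly distilled), ClCH2CH2Cl, 40 °C
Reagents that add atoms: 2-methylpropanal (5), CC(C)C=O
Why: The tertiary hydroxyl of 4 adds reversibly to 5 under acid catalysis to give hemiacetal 6; the phosphoric acid then holds the hemiacetal O–H on its P=O oxygen and activates the dienone through its P–OH, the hemiacetal oxygen adds to C2, the β-carbon of one enone arm, and the enol tautomerizes to leave the C3 methylene. The closest known reaction type is the chiral phosphoric acid-catalysed acetalization and oxa-Michael desymmetrization of para-quinols with aldehydes. The 1,3-dioxolane closes in the 5-exo-trig mode, and the step forms two C–O bonds (O1–C(acetal) and O2–C2) and three stereocentres. At C2 the two-atom tether can reach the β-carbon only on the face that carries O1, so the cis ring fusion follows from geometry, while the choice of C2 over C6 is made by the chiral pocket of the catalyst. C1 becomes stereogenic through that same choice and needs no control of its own. At the acetal carbon the hemiacetal epimers interconvert and the one that cyclizes with the isopropyl group on the convex face should react faster; this centre is removed again in step 8. The only selectivity the step needs is between the enantiotopic arms, for which the substrate has no bias; position and face are secured by the tether, and the remote carbonyl cannot be reached, which rules out 1,2-addition. The product is a full acetal with no free hydroxyl, so the conjugate addition should not reverse readily under the weakly acidic conditions.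

Step 4
Reactants: 7 [(2R,3aS,7aS)-5-oxo-2-(propan-2-yl)-3a,4,5,7a-tetrahydro-2H-1,3-benzodioxol-7a-yl]methyl benzoate
Product: 8 [(2R,3aS,7aS)-2-(propan-2-yl)-5-[(trimethylsilyl)oxy]-3a,7a-dihydro-2H-1,3-benzodioxol-7a-yl]methyl benzoate
Conditions: Me3SiCl, then LiN(SiMe3)2, THF, −78 °C (in situ quench); pentane work-up, used crude
Reagents that add atoms: chlorotrimethylsilane, C[Si](C)(C)Cl
Why: Kinetic enolization with in situ O-silylation: C3 holds the only enolizable hydrogens because C1 is quaternary, so only the cross-conjugated 2-silyloxy diene can form. Trapping in the flask at −78 °C keeps the lifetime of the enolate, which has the C2–O bond β to it, as short as possible. A silyl triflate with an amine base is avoided because that pair can cleave aldehyde-derived acetals.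

Step 5
Reactants: 8 [(2R,3aS,7aS)-2-(propan-2-yl)-5-[(trimethylsilyl)oxy]-3a,7a-dihydro-2H-1,3-benzodioxol-7a-yl]methyl benzoate
Product: 11 [(2R,3aS,4S,7aS)-4-hydroxy-5-oxo-2-(propan-2-yl)-3a,4,5,7a-tetrahydro-2H-1,3-benzodioxol-7a-yl]methyl benzoate, via silyloxy oxirane 9 (not isolated), via silyloxy ketone 10 (not isolated)
Conditions: mCPBA, NaHCO3, CH2Cl2, −20 → 0 °C; then citric acid, MeOH, 0 °C
Reagents that add atoms: 3-chloroperoxybenzoic acid, O=C(OO)c1cccc(Cl)c1
Why: Rubottom oxidation: the peracid epoxidizes the electron-rich enol ether alkene C3=C4 rather than C5=C6, the silyloxy oxirane opens with a 1,4-silyl shift to the α-silyloxy ketone, and mild acidic methanolysis removes the silyl group. C3 is set in the epoxidation: the reagent should approach on the α face, anti to the adjacent C2–O bond, with the dioxolane folded under the diene, which places O3 trans to O2.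

Step 6
Reactants: 11 [(2R,3aS,4S,7aS)-4-hydroxy-5-oxo-2-(propan-2-yl)-3a,4,5,7a-tetrahydro-2H-1,3-benzodioxol-7a-yl]methyl benzoate; 12 benzoyl chloride
Product: 13 (2R,3aS,4S,7aS)-7a-[(benzoyloxy)methyl]-5-oxo-2-(propan-2-yl)-3a,4,5,7a-tetrahydro-2H-1,3-benzodioxol-4-yl benzoate
Conditions: BzCl, pyridine, DMAP (cat.), CH2Cl2, 0 °C
Reagents that add atoms: benzoyl chloride (12), O=C(Cl)c1ccccc1
Why: Acylation through an acylpyridinium ion of the only free hydroxyl, since O1 and O2 are tied up in the acetal; the C3–O bond is untouched, so the configuration is retained. The weak base and low temperature are chosen so that C3 is not enolized and O2 is not lost.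

Step 7
Reactants: 13 (2R,3aS,4S,7aS)-7a-[(benzoyloxy)methyl]-5-oxo-2-(propan-2-yl)-3a,4,5,7a-tetrahydro-2H-1,3-benzodioxol-4-yl benzoate
Product: 14 (2R,3aS,4R,5S,7aS)-7a-[(benzoyloxy)methyl]-5-hydroxy-2-(propan-2-yl)-3a,4,5,7a-tetrahydro-2H-1,3-benzodioxol-4-yl benzoate
Conditions: NaBH4, CeCl3·7H2O, MeOH, −78 °C; AcOH quench at −78 °C
Reagents that add atoms: none
Why: Luche reduction: with CeCl3 (trivalent cerium) the hydride adds 1,2 to the enone and leaves the esters alone. Axial delivery onto the half-chair in which the C3 benzoate, O2 and C7 are all pseudo-equatorial (the other half-chair would set C7 and the benzoate 1,3-diaxial) comes from the α face and gives the pseudo-equatorial C4 hydroxyl, trans to the C3 benzoate and cis to O2. The cold acidic quench is meant to stop migration of the benzoate from O3 to O4.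

Step 8
Reactants: 14 (2R,3aS,4R,5S,7aS)-7a-[(benzoyloxy)methyl]-5-hydroxy-2-(propan-2-yl)-3a,4,5,7a-tetrahydro-2H-1,3-benzodioxol-4-yl benzoate
Product: 15 [(1S,2S,3R,4S)-3-(benzoyloxy)-1,2,4-trihydroxycyclohex-5-en-1-yl]methyl benzoate
Conditions: CF3CO2H/H2O (9:1), 0 °C → rt
Reagents that add atoms: none
Why: Acid hydrolysis of the aldehyde acetal through an oxocarbenium ion at the acetal carbon releases the C1/C2 diol and 5. The C–O bonds at C1 and C2 are not broken, so both configurations are kept, and benzoates do not migrate readily under acid.

## Compound list

1 | 4-(hydroxymethyl)phenol | OCc1ccc(O)cc1 | starting material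
2 | benzoic acid | O=C(O)c1ccccc1 | starting material
3 | (4-hydroxyphenyl)methyl benzoate | O=C(OCc1ccc(O)cc1)c1ccccc1 | intermediate
4 | (1-hydroxy-4-oxocyclohexa-2,5-dien-1-yl)methyl benzoate (achiral para-quinol) | O=C(OCC1(O)C=CC(=O)C=C1)c1ccccc1 | intermediate
5 | 2-methylpropanal | CC(C)C=O | starting material
6 | {1-[(1R)-1-hydroxy-2-methylpropoxy]-4-oxocyclohexa-2,5-dien-1-yl}methyl benzoate (hemiacetal on O1; the epimer that cyclizes is drawn) | O=C(OCC1(O[C@@H](O)C(C)C)C=CC(=O)C=C1)c1ccccc1 | intermediate (not isolated)
7 | [(2R,3aS,7aS)-5-oxo-2-(propan-2-yl)-3a,4,5,7a-tetrahydro-2H-1,3-benzodioxol-7a-yl]methyl benzoate (cis-fused dioxolane across O1/O2, isopropyl on the convex face, C4 ketone, C5=C6) | O=C(OC[C@@]1(O2)C=CC(=O)C[C@@H]1O[C@H]2C(C)C)c1ccccc1 | intermediate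
8 | [(2R,3aS,7aS)-2-(propan-2-yl)-5-[(trimethylsilyl)oxy]-3a,7a-dihydro-2H-1,3-benzodioxol-7a-yl]methyl benzoate (silyl dienol ether, C3=C4 and C5=C6) | O=C(OC[C@@]1(O2)C=CC(O[Si](C)(C)C)=C[C@@H]1O[C@H]2C(C)C)c1ccccc1 | intermediate
9 | silyloxy oxirane of 8 across C3–C4, oxirane oxygen on the α face, trimethylsilyloxy on C4 | O=C(OC[C@@]1(O2)C=C[C@@]3(O[Si](C)(C)C)O[C@H]3[C@@H]1O[C@H]2C(C)C)c1ccccc1 | intermediate (not isolated)
10 | O3-trimethylsilyl ether of 11 (α-silyloxy ketone) | O=C(OC[C@@]1(O2)C=CC(=O)[C@@H](O[Si](C)(C)C)[C@@H]1O[C@H]2C(C)C)c1ccccc1 | intermediate (not isolated)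
11 | [(2R,3aS,4S,7aS)-4-hydroxy-5-oxo-2-(propan-2-yl)-3a,4,5,7a-tetrahydro-2H-1,3-benzodioxol-7a-yl]methyl benzoate (C3 hydroxyl α, trans to O2) | O=C(OC[C@@]1(O2)C=CC(=O)[C@@H](O)[C@@H]1O[C@H]2C(C)C)c1ccccc1 | intermediate
12 | benzoyl chloride | O=C(Cl)c1ccccc1 | starting material
13 | (2R,3aS,4S,7aS)-7a-[(benzoyloxy)methyl]-5-oxo-2-(propan-2-yl)-3a,4,5,7a-tetrahydro-2H-1,3-benzodioxol-4-yl benzoate | O=C(OC[C@@]1(O2)C=CC(=O)[C@@H](OC(=O)c3ccccc3)[C@@H]1O[C@H]2C(C)C)c1ccccc1 | intermediate
14 | (2R,3aS,4R,5S,7aS)-7a-[(benzoyloxy)methyl]-5-hydroxy-2-(propan-2-yl)-3a,4,5,7a-tetrahydro-2H-1,3-benzodioxol-4-yl benzoate (C4 hydroxyl β) | O=C(OC[C@@]1(O2)C=C[C@H](O)[C@@H](OC(=O)c3ccccc3)[C@@H]1O[C@H]2C(C)C)c1ccccc1 | intermediate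
15 | [(1S,2S,3R,4S)-3-(benzoyloxy)-1,2,4-trihydroxycyclohex-5-en-1-yl]methyl benzoate | O=C(OC[C@@]1(O)C=C[C@H](O)[C@@H](OC(=O)c2ccccc2)[C@@H]1O)c1ccccc1 | target

## Step count and least certain steps

Total: 8 steps. Longest linear sequence: 8 steps (1 → 15).

**Step 3 (key step).** The most likely failure is incomplete discrimination between the two enone arms. The tertiary hydroxyl of 4 is hindered and made less nucleophilic by the neighbouring ester, so the hemiacetal forms slowly, and a racemic background cyclization (uncatalysed, or promoted by traces of carboxylic acid in autoxidized aldehyde) can then compete. Fallback, setting out from 4: the same oxygen is delivered by a boron tether instead of a carbon one. Phenylboronic acid and a quinine- or quinidine-derived tertiary amine–thiourea catalyst (whichever series leads to 1S,2S) in toluene (the known hemiester oxa-Michael addition of γ-hydroxy enones) should give the cyclic phenylboronate spanning O1 and O2 of [(1S,2S)-1,2-dihydroxy-4-oxocyclohex-5-en-1-yl]methyl benzoate F1. Exchange of boron onto pinacol should free the diol [(1S,2S)-1,2-dihydroxy-4-oxocyclohex-5-en-1-yl]methyl benzoate F2. Acetalization of F2 with 5 (PPTS, MgSO4, CH2Cl2), under conditions where the isopropyl group can settle on the convex face, returns to the route at 7.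

**Step 4.** The most likely failure is loss of the C2–O bond by β-elimination from the C3 enolate before it is silylated, whenever that bond lines up with the enolate π system; this unravels the acetal. Fallback, setting out from 7: enolate chemistry is avoided altogether. Heating 7 with Mn(OAc)3·2H2O (trivalent manganese) and an excess of 2 in benzene, the known α′-acyloxylation of enones by carboxylate transfer under acidic conditions, should place the benzoate on C3 trans to O2 and rejoin the route at 13, two steps shorter. No compound outside the main list arises (entry F0).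

**Step 5.** The most likely failure is poor facial selectivity of the epoxidation, if the diene reacts through the half-chair in which C7 is pseudo-axial and screens the α face of C3. Fallback, setting out from 8: the oxidation is run as written, and whatever falls out as the C3 epimer [(2R,3aS,4R,7aS)-4-hydroxy-5-oxo-2-(propan-2-yl)-3a,4,5,7a-tetrahydro-2H-1,3-benzodioxol-7a-yl]methyl benzoate F3 is esterified with inversion instead of retention (2, PPh3, DIAD, THF; Mitsunobu reaction at an α-keto carbinol). This returns to the route at 13, so both epimers of the oxidation converge.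

**Step 7.** The most likely failure is hydride delivery on the β face through the minor half-chair, or migration of the C3 benzoate to the new C4 alkoxide before the quench. Fallback, setting out from 13: if the reduction gives the C4 epimer (2R,3aS,4R,5R,7aS)-7a-[(benzoyloxy)methyl]-5-hydroxy-2-(propan-2-yl)-3a,4,5,7a-tetrahydro-2H-1,3-benzodioxol-4-yl benzoate F4, its carbinol is inverted by Mitsunobu esterification with chloroacetic acid (PPh3, DIAD) to the chloroacetate (2R,3aS,4R,5S,7aS)-7a-[(benzoyloxy)methyl]-5-[(chloroacetyl)oxy]-2-(propan-2-yl)-3a,4,5,7a-tetrahydro-2H-1,3-benzodioxol-4-yl benzoate F5. The chloroacetyl group is then removed selectively with thiourea and NaHCO3 in EtOH, which leaves benzoates alone, and the route is rejoined at 14.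

**Step 8.** The most likely failure is ionization in acid strong enough to open an aldehyde-derived dioxolane flanked by electron-poor carbons: at C4 (helped by the trans C3 benzoate) or at C1, with scrambling of esters and configuration. Fallback, setting out from 13: the order of the last two operations is exchanged. Aqueous CF3CO2H on 13 should give the diol enone [(1S,2S,3S)-3-(benzoyloxy)-1,2-dihydroxy-4-oxocyclohex-5-en-1-yl]methyl benzoate F6. While C4 is still a carbonyl there is no carbinol to ionize, and a cation at C1 would be destabilized by the enone. Luche reduction of F6 under the conditions of step 7 then leads directly to 15.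

## Further compounds

F1 | step 3 | cyclic phenylboronate spanning O1 and O2 of [(1S,2S)-1,2-dihydroxy-4-oxocyclohex-5-en-1-yl]methyl benzoate | O=C(OC[C@@]1(O2)C=CC(=O)C[C@@H]1OB2c1ccccc1)c1ccccc1
F2 | step 3 | [(1S,2S)-1,2-dihydroxy-4-oxocyclohex-5-en-1-yl]methyl benzoate | O=C(OC[C@@]1(O)C=CC(=O)C[C@@H]1O)c1ccccc1
F0 | step 4 | none | none
F3 | step 5 | [(2R,3aS,4R,7aS)-4-hydroxy-5-oxo-2-(propan-2-yl)-3a,4,5,7a-tetrahydro-2H-1,3-benzodioxol-7a-yl]methyl benzoate | O=C(OC[C@@]1(O2)C=CC(=O)[C@H](O)[C@@H]1O[C@H]2C(C)C)c1ccccc1
F4 | step 7 | (2R,3aS,4R,5R,7aS)-7a-[(benzoyloxy)methyl]-5-hydroxy-2-(propan-2-yl)-3a,4,5,7a-tetrahydro-2H-1,3-benzodioxol-4-yl benzoate | O=C(OC[C@@]1(O2)C=C[C@@H](O)[C@@H](OC(=O)c3ccccc3)[C@@H]1O[C@H]2C(C)C)c1ccccc1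
F5 | step 7 | (2R,3aS,4R,5S,7aS)-7a-[(benzoyloxy)methyl]-5-[(chloroacetyl)oxy]-2-(propan-2-yl)-3a,4,5,7a-tetrahydro-2H-1,3-benzodioxol-4-yl benzoate | O=C(OC[C@@]1(O2)C=C[C@H](OC(=O)CCl)[C@@H](OC(=O)c3ccccc3)[C@@H]1O[C@H]2C(C)C)c1ccccc1
F6 | step 8 | [(1S,2S,3S)-3-(benzoyloxy)-1,2-dihydroxy-4-oxocyclohex-5-en-1-yl]methyl benzoate | O=C(OC[C@@]1(O)C=CC(=O)[C@@H](OC(=O)c2ccccc2)[C@@H]1O)c1ccccc1
A1 | alternative 1 | 5-[(tert-butyldimethylsilyl)oxy]-1-{[(tert-butyldimethylsilyl)oxy]methyl}-4,6-bis[(4-methoxybenzyl)oxy]cyclohex-2-en-1-ol, tertiary hydroxyl cis to the C6 ether | CC(C)(C)[Si](C)(C)OC[C@@]1(O)C=C[C@H](OCc2ccc(OC)cc2)[C@@H](O[Si](C)(C)C(C)(C)C)[C@@H]1OCc1ccc(OC)cc1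
A2 | alternative 1 | (Z)-1,4-bis[(tert-butyldimethylsilyl)oxy]-7-iodo-3,5-bis[(4-methoxybenzyl)oxy]hept-6-en-2-one | CC(C)(C)[Si](C)(C)OCC(=O)[C@@H](OCc1ccc(OC)cc1)[C@H](O[Si](C)(C)C(C)(C)C)[C@@H](OCc1ccc(OC)cc1)/C=C\I
A3 | alternative 2 | 6-[(tert-butyldimethylsilyl)oxy]-4-hydroxy-1-oxaspiro[2.5]oct-7-en-5-yl benzoate, oxirane oxygen cis to the hydroxyl | C1O[C@@]12C=C[C@H](O[Si](C)(C)C(C)(C)C)[C@@H](OC(=O)c3ccccc3)[C@@H]2O
A4 | alternative 2 | 6-[(tert-butyldimethylsilyl)oxy]-2-hydroxy-3-methylidenecyclohex-4-en-1-yl benzoate | C=C1C=C[C@H](O[Si](C)(C)C(C)(C)C)[C@@H](OC(=O)c2ccccc2)[C@@H]1O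
A5 | alternative 3 | [8-(benzoyloxy)-7-hydroxy-2,3-dioxabicyclo[2.2.2]oct-5-en-1-yl]methyl benzoate, peroxide bridge syn to the hydroxyl | O=C(OC[C@@]1(OO2)C=C[C@H]2[C@@H](OC(=O)c3ccccc3)[C@@H]1O)c1ccccc1
A6 | alternative 3 | trans-[5-(benzoyloxy)-6-hydroxycyclohexa-1,3-dien-1-yl]methyl benzoate | O=C(OCC1=CC=C[C@@H](OC(=O)c2ccccc2)[C@@H]1O)c1ccccc1
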